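**Plan**

- Retrosynthesis: the last step back from the target restores four benzyl ethers and a chalcone C=C in the ring A arm. Ring B (B1 = chain carbon, B3 = aryloxy carbon, B4 = hydroxyl carbon) is then lowered by two hydrogens to a 4-alkyl-2-aryloxycyclohex-2-enone. Its B1–B6 and B2–B3 bonds are cut to give an aryloxymethyl vinyl ketone and a 5-aryl-5-oxopentanal.
- Enabling feature: on ring B the hydroxyl (B4) is ortho to the ether oxygen (B3) and para to the chain (B1). B4 can therefore be a ketone carbon, B3 an aryloxy-activated enolate carbon and B2 a former formyl carbon.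
- Further cuts: the O–CH2 bond of the vinyl ketone (vanillin + 2-vinyloxirane), the chalcone C=C (Claisen–Schmidt) and the aryl–CO bond of the aldehyde (aryllithium + δ-valerolactone).
- Forward order: the ring A arm carrying the vinyl ketone (steps 1–4) and the keto aldehyde (steps 5–7) are made in parallel. Ring B is then closed by Michael/aldol annulation, aromatised, and a single hydrogenation removes the benzyl groups and saturates the chalcone. The diaryl ether oxygen is the vanillin phenol oxygen throughout, so no aryl–oxygen coupling is needed.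
- Stereochemistry: the target is achiral. The carbinol centre from vinyloxirane and the B1 centre of the cyclohexenone are racemic and are erased by oxidation and by aromatisation. The E chalcone geometry is thermodynamic and disappears on hydrogenation.

Key step: step 8

Assumption: racemic compounds are written as one enantiomer in the SMILES. The ring A arm is carried as the chalcone because the final hydrogenation that cleaves the benzyl ethers also saturates it.

**Step 1**
Reactants: 1 resacetophenone (2,4-dihydroxyacetophenone)
Product: 2 bis(benzyl ether) 1-[2,4-bis(benzyloxy)phenyl]ethan-1-one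
Conditions: BnBr (2.4 equiv), K2CO3 (3 equiv), DMF, 80 °C
Reagents that add atoms: benzyl bromide, BrCc1ccccc1
Why: Williamson ether synthesis on both phenols; heating in DMF overcomes the hydrogen bond that slows alkylation of the ortho hydroxyl.

**Step 2**
Reactants: 3 vanillin; 4 2-vinyloxirane (racemic)
Product: 5 hydroxy ether 4-[(2-hydroxybut-3-en-1-yl)oxy]-3-methoxybenzaldehyde (racemic)
Conditions: K2CO3 (0.2 equiv), DMF, 75 °C, sealed tube
Reagents that add atoms: none
Why: Base-catalysed SN2 opening of the epoxide by the vanillin phenoxide at the unsubstituted ring carbon, the alkoxide formed regenerating phenoxide; the carbinol centre is the untouched epoxide carbon and stays racemic.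

**Step 3**
Reactants: 5 hydroxy ether; 2 bis(benzyl ether) ketone
Product: 6 chalcone alcohol (E)-1-[2,4-bis(benzyloxy)phenyl]-3-{4-[(2-hydroxybut-3-en-1-yl)oxy]-3-methoxyphenyl}prop-2-en-1-one (racemic)
Conditions: KOH (50% aq.), EtOH, rt
Reagents that add atoms: none
Why: Claisen–Schmidt condensation of the methyl ketone enolate with a non-enolisable aryl aldehyde, E1cB dehydration giving the E enone under thermodynamic control; the secondary alcohol is inert to hydroxide.

**Step 4**
Reactants: 6 chalcone alcohol
Product: 7 vinyl ketone 1-{4-[(E)-3-[2,4-bis(benzyloxy)phenyl]-3-oxoprop-1-en-1-yl]-2-methoxyphenoxy}but-3-en-2-one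
Conditions: Dess–Martin periodinane (1.3 equiv), CH2Cl2, 0 °C to rt; used at once in step 8
Reagents that add atoms: none
Why: Dess–Martin oxidation of a secondary allylic alcohol to the enone under mild, non-basic conditions that should spare the chalcone and the benzyl ethers and limit polymerisation of the vinyl ketone.

**Step 5**
Reactants: 8 4-bromoresorcinol (4-bromobenzene-1,3-diol)
Product: 9 aryl bromide 2,4-bis(benzyloxy)-1-bromobenzene
Conditions: BnBr (2.2 equiv), K2CO3 (3 equiv), DMF, 50 °C
Reagents that add atoms: benzyl bromide, BrCc1ccccc1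
Why: Williamson ether synthesis on two unhindered phenols.

**Step 6**
Reactants: 9 aryl bromide; 10 δ-valerolactone (oxan-2-one)
Product: 13 hydroxy ketone 1-[2,4-bis(benzyloxy)phenyl]-5-hydroxypentan-1-one, via aryllithium 11 (not isolated), via lithium lactolate 12 (not isolated)
Conditions: n-BuLi (1.05 equiv), THF, −78 °C; inverse addition to 10 (1.2 equiv), −78 °C; AcOH, −78 °C to rt
Reagents that add atoms: none
Why: Bromine–lithium exchange followed by acylation of the aryllithium by the lactone; the tetrahedral lithium lactolate persists at −78 °C and so blocks a second addition, and opens to the δ-hydroxy aryl ketone on protonation.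

**Step 7**
Reactants: 13 hydroxy ketone
Product: 14 keto aldehyde 5-[2,4-bis(benzyloxy)phenyl]-5-oxopentanal
Conditions: Dess–Martin periodinane (1.2 equiv), CH2Cl2, rt; used without storage
Reagents that add atoms: none
Why: Dess–Martin oxidation stops cleanly at the aldehyde, and the 1,5-keto aldehyde cannot close on itself because either intramolecular aldol would form a four-membered ring.

**Step 8**
Reactants: 7 vinyl ketone; 14 keto aldehyde
Product: 17 cyclohexenone 2-{4-[(E)-3-[2,4-bis(benzyloxy)phenyl]-3-oxoprop-1-en-1-yl]-2-methoxyphenoxy}-4-{3-[2,4-bis(benzyloxy)phenyl]-3-oxopropyl}cyclohex-2-en-1-one (racemic), via keto aldehyde 15 (not isolated), via ketol 16 (not isolated)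
Conditions: Et2NH (0.3 equiv), CH2Cl2, 0 °C to rt; then solvent exchange, LiOH·H2O (0.3 equiv), i-PrOH, rt
Reagents that add atoms: none
Why: Diethylamine condenses only with the aldehyde of 14 to give an enamine whose β-carbon (future B1) adds to the unsubstituted terminus of the vinyl ketone of 7 (future B6), and hydrolysis returns the amine and leaves the 1,5-keto aldehyde 15. The closest known reaction type is the amine-catalysed Michael addition of aldehydes to alkyl vinyl ketones followed by aldol cyclodehydration to 4-substituted cyclohexenones, an organocatalytic Robinson annulation. Lithium hydroxide then enolises the ring ketone toward the aryloxy-bearing methylene (B3), its more acidic α-position, and this enolate attacks the formyl carbon (B2) in a 6-(enolexo)-exo-trig aldol; E1cB loss of water from ketol 16 gives the conjugated 2-aryloxy enone. The B1 stereocentre arises in the Michael step without control, so 17 is racemic, which is of no consequence because B1 becomes an sp2 carbon in step 9. The step needs chemoselectivity among two enones and three carbonyl groups: the terminal vinyl ketone is far more electrophilic than the β-aryl chalcone, and only the aldehyde forms an enamine at a useful rate. It also needs a single ring closure: the aldehyde is the only strongly electrophilic carbonyl and B3 is the only enolisable carbon that can reach it through a six-membered ring, while the two conceivable six-membered ketone-to-ketone aldols are reversible and are drained by the irreversible dehydration of 16.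

**Step 9**
Reactants: 17 cyclohexenone
Product: 18 phenol (E)-1-[2,4-bis(benzyloxy)phenyl]-3-[4-(5-{3-[2,4-bis(benzyloxy)phenyl]-3-oxopropyl}-2-hydroxyphenoxy)-3-methoxyphenyl]prop-2-en-1-one
Conditions: Pd(OCOCF3)2 (5 mol%), 2-(dimethylamino)pyridine (10 mol%), TsOH·H2O (20 mol%), O2 (1 atm), DMSO, 80 °C
Reagents that add atoms: none
Why: Palladium-catalysed aerobic dehydrogenation of a cyclohexenone: a divalent palladium enolate at B5 undergoes β-hydride elimination from B6 to the 2,5-dienone, whose B1 hydrogen shifts to oxygen to give the phenol while oxygen reoxidises the metal; dehydrogenation that strays to the saturated aryl ketone arm would only create a second chalcone, which step 10 saturates.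

**Step 10**
Reactants: 18 phenol
Product: 19 verbenachalcone
Conditions: H2 (1 atm), Pd/C (10 wt%), EtOAc–MeOH, rt
Reagents that add atoms: none
Why: Heterogeneous catalytic hydrogenation and hydrogenolysis: the chalcone C=C is saturated and the four benzyl aryl ethers are cleaved, while the electron-rich aryl ketones and the diaryl ether should be inert at 1 atm.

**Compound list**

1 | 2,4-dihydroxyacetophenone (resacetophenone) | CC(=O)c1ccc(O)cc1O | starting material
2 | 1-[2,4-bis(benzyloxy)phenyl]ethan-1-one | CC(=O)c1ccc(OCc2ccccc2)cc1OCc1ccccc1 | intermediate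
3 | vanillin (4-hydroxy-3-methoxybenzaldehyde) | COc1cc(C=O)ccc1O | starting material
4 | 2-vinyloxirane (racemic, one enantiomer drawn) | C=C[C@@H]1CO1 | starting material
5 | 4-[(2-hydroxybut-3-en-1-yl)oxy]-3-methoxybenzaldehyde (racemic, one enantiomer drawn) | COc1cc(C=O)ccc1OC[C@H](O)C=C | intermediate
6 | (E)-1-[2,4-bis(benzyloxy)phenyl]-3-{4-[(2-hydroxybut-3-en-1-yl)oxy]-3-methoxyphenyl}prop-2-en-1-one (racemic, one enantiomer drawn) | COc1cc(/C=C/C(=O)c2ccc(OCc3ccccc3)cc2OCc2ccccc2)ccc1OC[C@H](O)C=C | intermediate
7 | 1-{4-[(E)-3-[2,4-bis(benzyloxy)phenyl]-3-oxoprop-1-en-1-yl]-2-methoxyphenoxy}but-3-en-2-one | C=CC(=O)COc1ccc(/C=C/C(=O)c2ccc(OCc3ccccc3)cc2OCc2ccccc2)cc1OC | intermediate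
8 | 4-bromoresorcinol (4-bromobenzene-1,3-diol) | Oc1ccc(Br)c(O)c1 | starting material
9 | 2,4-bis(benzyloxy)-1-bromobenzene | Brc1ccc(OCc2ccccc2)cc1OCc1ccccc1 | intermediate
10 | δ-valerolactone (oxan-2-one) | O=C1CCCCO1 | starting material
11 | [2,4-bis(benzyloxy)phenyl]lithium | [Li]c1ccc(OCc2ccccc2)cc1OCc1ccccc1 | intermediate
12 | lithium 2-[2,4-bis(benzyloxy)phenyl]oxan-2-olate | [Li+].[O-]C1(CCCCO1)c1ccc(OCc2ccccc2)cc1OCc1ccccc1 | intermediate
13 | 1-[2,4-bis(benzyloxy)phenyl]-5-hydroxypentan-1-one | OCCCCC(=O)c1ccc(OCc2ccccc2)cc1OCc1ccccc1 | intermediate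
14 | 5-[2,4-bis(benzyloxy)phenyl]-5-oxopentanal | O=CCCCC(=O)c1ccc(OCc2ccccc2)cc1OCc1ccccc1 | intermediate
15 | 2-{3-[2,4-bis(benzyloxy)phenyl]-3-oxopropyl}-6-{4-[(E)-3-[2,4-bis(benzyloxy)phenyl]-3-oxoprop-1-en-1-yl]-2-methoxyphenoxy}-5-oxohexanal (racemic, one enantiomer drawn) | O=C[C@H](CCC(=O)c1ccc(OCc2ccccc2)cc1OCc1ccccc1)CCC(=O)COc1ccc(/C=C/C(=O)c2ccc(OCc3ccccc3)cc2OCc2ccccc2)cc1OC | intermediate
16 | 2-{4-[(E)-3-[2,4-bis(benzyloxy)phenyl]-3-oxoprop-1-en-1-yl]-2-methoxyphenoxy}-4-{3-[2,4-bis(benzyloxy)phenyl]-3-oxopropyl}-3-hydroxycyclohexan-1-one (mixture of diastereomers at the hydroxyl and aryloxy carbons, racemic, chain-bearing carbon drawn as one enantiomer) | COc1cc(/C=C/C(=O)c2ccc(OCc3ccccc3)cc2OCc2ccccc2)ccc1OC1C(O)[C@H](CCC(=O)c2ccc(OCc3ccccc3)cc2OCc2ccccc2)CCC1=O | intermediate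
17 | 2-{4-[(E)-3-[2,4-bis(benzyloxy)phenyl]-3-oxoprop-1-en-1-yl]-2-methoxyphenoxy}-4-{3-[2,4-bis(benzyloxy)phenyl]-3-oxopropyl}cyclohex-2-en-1-one (racemic, one enantiomer drawn) | COc1cc(/C=C/C(=O)c2ccc(OCc3ccccc3)cc2OCc2ccccc2)ccc1OC1=C[C@H](CCC(=O)c2ccc(OCc3ccccc3)cc2OCc2ccccc2)CCC1=O | intermediate
18 | (E)-1-[2,4-bis(benzyloxy)phenyl]-3-[4-(5-{3-[2,4-bis(benzyloxy)phenyl]-3-oxopropyl}-2-hydroxyphenoxy)-3-methoxyphenyl]prop-2-en-1-one | COc1cc(/C=C/C(=O)c2ccc(OCc3ccccc3)cc2OCc2ccccc2)ccc1Oc1cc(CCC(=O)c2ccc(OCc3ccccc3)cc2OCc2ccccc2)ccc1O | intermediate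
19 | verbenachalcone | COc1cc(CCC(=O)c2ccc(O)cc2O)ccc1Oc1cc(CCC(=O)c2ccc(O)cc2O)ccc1O | target

**Step count and risks**

Total steps: 10. Longest linear sequence: 6 steps (for example steps 2, 3, 4, 8, 9, 10 from vanillin).

Steps most likely to fail:

Step 8. The free secondary amine may start oligomerisation of the aryloxymethyl vinyl ketone by conjugate addition, and the aldehyde may condense with itself. Either process could outrun the cross Michael addition, and the base stage could stall at the ketol. The fallback sets out from 14 and uses a preformed enamine, so that no free amine meets the vinyl ketone. Condensation of 14 with pyrrolidine (K2CO3, toluene, 0 °C, excess amine removed under vacuum) should give the enamine (E)-1-[2,4-bis(benzyloxy)phenyl]-5-(pyrrolidin-1-yl)pent-4-en-1-one F1. Stork enamine Michael addition of F1 to 7 in dry toluene, followed by warming in an aqueous AcOH/NaOAc buffer, should hydrolyse the adduct and cyclodehydrate it. The route is rejoined at 17.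

Step 9. The dehydrogenation may stop at partial conversion through deposition of palladium metal, or turnover may be slow because the electron-rich aryloxy enone binds the catalyst, leaving mixtures of oxidation levels. The fallback sets out from 17 and needs no selectivity among the enolisable ketones. Exhaustive silylation (TMSOTf, Et3N, CH2Cl2, 0 °C) should give the bis(trimethylsilyl enol ether) of 17 F2, with a ring dienol ether across B4–B5 and a Z enol ether of the saturated aryl ketone. Saegusa–Ito oxidation with stoichiometric Pd(OAc)2 (divalent palladium) in MeCN should then oxidise both enol ethers: the ring dienone tautomerises to the phenol and the side chain becomes a second chalcone. The product is the phenol bis-chalcone (E,E)-3,3′-[(ring A/ring B diaryl ether)]bis{1-[2,4-bis(benzyloxy)phenyl]prop-2-en-1-one} F3. F3 is hydrogenated under the conditions of step 10, which saturate both double bonds and cleave the benzyl ethers. The route is rejoined at 19.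

Step 2. The phenoxide may attack the allylic epoxide carbon or the alkene terminus (SN2′) as well as the terminal carbon, giving regioisomeric ethers that would be hard to separate. The fallback sets out from 3 and uses an electrophile that cannot form an epoxide. Commercial 2-hydroxybut-3-en-1-yl tosylate (either enantiomer serves, since the carbinol is oxidised in step 4) is silylated (TBSCl, imidazole, DMF) to 2-[(tert-butyldimethylsilyl)oxy]but-3-en-1-yl 4-methylbenzenesulfonate F4. Williamson alkylation of 3 with F4 (K2CO3, DMF, 70 °C) should give the silyl ether 4-({2-[(tert-butyldimethylsilyl)oxy]but-3-en-1-yl}oxy)-3-methoxybenzaldehyde F5. Desilylation (TBAF, THF, 0 °C) rejoins the route at 5.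

**Further compounds**

F1 | step 8 | (E)-1-[2,4-bis(benzyloxy)phenyl]-5-(pyrrolidin-1-yl)pent-4-en-1-one | O=C(CC/C=C/N1CCCC1)c1ccc(OCc2ccccc2)cc1OCc1ccccc1
F2 | step 9 | bis(trimethylsilyl enol ether) of 17 (ring dienol ether across B4–B5, Z enol ether of the saturated aryl ketone; racemic, one enantiomer drawn) | COc1cc(/C=C/C(=O)c2ccc(OCc3ccccc3)cc2OCc2ccccc2)ccc1OC1=C[C@H](C/C=C(\O[Si](C)(C)C)c2ccc(OCc3ccccc3)cc2OCc2ccccc2)CC=C1O[Si](C)(C)C
F3 | step 9 | (E)-1-[2,4-bis(benzyloxy)phenyl]-3-[4-(5-{(E)-3-[2,4-bis(benzyloxy)phenyl]-3-oxoprop-1-en-1-yl}-2-hydroxyphenoxy)-3-methoxyphenyl]prop-2-en-1-one | COc1cc(/C=C/C(=O)c2ccc(OCc3ccccc3)cc2OCc2ccccc2)ccc1Oc1cc(/C=C/C(=O)c2ccc(OCc3ccccc3)cc2OCc2ccccc2)ccc1O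
F4 | step 2 | 2-[(tert-butyldimethylsilyl)oxy]but-3-en-1-yl 4-methylbenzenesulfonate (one enantiomer drawn) | C=C[C@@H](O[Si](C)(C)C(C)(C)C)COS(=O)(=O)c1ccc(C)cc1
F5 | step 2 | 4-({2-[(tert-butyldimethylsilyl)oxy]but-3-en-1-yl}oxy)-3-methoxybenzaldehyde (one enantiomer drawn) | COc1cc(C=O)ccc1OC[C@H](O[Si](C)(C)C(C)(C)C)C=C
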